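**Retrosynthetic overview**
1. Locants: C1 = ring C=O, C2=C3 = alkene, C4 = CH–OAc, C5 = ring C–OH, C1' = side-chain CH–OH. The last operations only handle oxygen groups: O1' silyl ether off, O4 acetate on, O4/O5 acetonide off.
2. Key disconnection: C5–C1', a directed aldol addition of a C8 bicyclic enone acetonide (as its C5 lithium enolate) to the C15 aldehyde pentadecanal. This completes the carbon skeleton and sets the tetrasubstituted C5 and the carbinol C1' in one operation.
3. Enabling feature: the cis pair O4/O5 on the adjacent ring carbons C4 and C5, next to C1=O. Tied into a cis-fused 1,3-dioxolane, it leaves C5–H as the only α-hydrogen, locks the enolate geometry (O5 cis to the enolate oxygen) and leaves only the convex face of C5 open.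
4. The enone acetonide goes back to (1S,4R)-cis-4-acetoxycyclopent-2-en-1-ol by syn-dihydroxylation, acetonide formation and oxidation with β-elimination of acetate.
5. Ring order: the carbocycle (ring A) comes with the starting material. The temporary dioxolane (ring B) is closed in step 2 and opened in step 6. No other ring is formed.

Key step: step 4

Assumption: (1S,4R)-cis-4-acetoxycyclopent-2-en-1-ol and pentadecanal are taken as commercially available; the aldehyde is distilled before use.

**Step 1**
Reactants: 1 (1S,4R)-cis-4-acetoxycyclopent-2-en-1-ol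
Product: 2 (1R,2R,3R,4S)-2,3,4-trihydroxycyclopentyl acetate
Conditions: OsO4 (cat.), NMO, acetone–H2O (4:1), 0 °C → rt
Reagents that add atoms: N-methylmorpholine N-oxide, C[N+]1([O-])CCOCC1; water, O
Why: In this catalytic OsO4/NMO syn-dihydroxylation the oxidant should add suprafacially to the ring face opposite the two cis allylic oxygen substituents, which places both new hydroxyls cis to each other and trans to OH and OAc.

**Step 2**
Reactants: 2 (1R,2R,3R,4S)-2,3,4-trihydroxycyclopentyl acetate
Product: 3 (3aS,4R,6S,6aR)-6-hydroxy-2,2-dimethyltetrahydro-4H-cyclopenta[d][1,3]dioxol-4-yl acetate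
Conditions: Me2C(OMe)2, TsOH·H2O (cat.), acetone, rt
Reagents that add atoms: 2,2-dimethoxypropane, COC(C)(C)OC
Why: In this acid-catalysed transketalisation (acetonide formation) only the cis diol can close a five-membered dioxolane, because the third hydroxyl is trans to its neighbour, so it stays free and no stereocentre is touched.

**Step 3**
Reactants: 3 (3aS,4R,6S,6aR)-6-hydroxy-2,2-dimethyltetrahydro-4H-cyclopenta[d][1,3]dioxol-4-yl acetate
Product: 5 (3aS,6aS)-2,2-dimethyl-3a,6a-dihydro-4H-cyclopenta[d][1,3]dioxol-4-one, via keto acetate 4 (not isolated)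
Conditions: Dess–Martin periodinane, CH2Cl2, rt; then Et3N, rt, same flask
Reagents that add atoms: none
Why: Dess–Martin oxidation gives ketone 4, whose acidified CH2 group lets Et3N expel the β-acetate by E1cB elimination, while the α-alkoxy centre cannot epimerise because that would need a trans-fused bicyclo[3.3.0] system.

**Step 4**
Reactants: 5 (3aS,6aS)-2,2-dimethyl-3a,6a-dihydro-4H-cyclopenta[d][1,3]dioxol-4-one; 6 pentadecanal
Product: 9 (3aS,6aS)-3a-[(1S)-1-hydroxypentadecyl]-2,2-dimethyl-3a,6a-dihydro-4H-cyclopenta[d][1,3]dioxol-4-one, via lithium enolate 7 (not isolated), via lithium aldolate 8 (not isolated)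
Conditions: LiN(iPr)2 (commercial solution), THF, −78 °C, slow addition of 5; then 6, −78 °C; AcOH/THF quench at −78 °C
Reagents that add atoms: none
Why: Slow addition of 5 to the hindered amide base removes the only α-hydrogen (C5–H; C2 is vinylic), and the cross-conjugated lithium enolate 7 adds to the carbonyl of 6 through a lithium-bridged six-membered transition state to give aldolate 8, which is protonated cold. The closest known reaction type is the directed aldol addition of lithium enolates of 4-oxygenated cyclopent-2-enones and of dioxolane-tethered α-alkoxy carbonyl compounds, an established way to tetrasubstituted carbinol carbons. No ring is closed in this step; ring B only steers it. C5 is controlled by the ring fusion: bond formation syn to the C4–O bond would give a trans-fused bicyclo[3.3.0]octane, so the aldehyde enters on the convex face, anti to O4, and O5 stays cis to O4. C1' is controlled by the ring-locked enolate geometry (O5 cis and C4 trans to OLi): in the chair Zimmerman–Traxler arrangement with the tetradecyl chain equatorial, O1' ends up syn to O5 along the C1–C5–C1'–C2' backbone, which is the (1'S) configuration. The step needs α'-deprotonation rather than conjugate or self-Michael addition (hindered base, inverse addition, −78 °C), survival of the enolate (β-loss of O4 would expel a poor alkoxide leaving group and give an antiaromatic cyclopentadienone), and no retro-aldol equilibration (short time, acid quench at −78 °C).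

**Step 5**
Reactants: 9 (3aS,6aS)-3a-[(1S)-1-hydroxypentadecyl]-2,2-dimethyl-3a,6a-dihydro-4H-cyclopenta[d][1,3]dioxol-4-one
Product: 10 (3aR,6aS)-3a-[(1S)-1-{[tert-butyl(dimethyl)silyl]oxy}pentadecyl]-2,2-dimethyl-3a,6a-dihydro-4H-cyclopenta[d][1,3]dioxol-4-one (same spatial arrangement; the C3a descriptor changes only through CIP priorities)
Conditions: TBSOTf, 2,6-lutidine, CH2Cl2, −78 → 0 °C
Reagents that add atoms: tert-butyldimethylsilyl trifluoromethanesulfonate, CC(C)(C)[Si](C)(C)OS(=O)(=O)C(F)(F)F
Why: Silyl ether formation with a silyl triflate and a hindered pyridine base is reactive enough for a carbinol next to a quaternary carbon, is too weakly basic to start a retro-aldol, and touches no stereocentre.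

**Step 6**
Reactants: 10 (3aR,6aS)-3a-[(1S)-1-{[tert-butyl(dimethyl)silyl]oxy}pentadecyl]-2,2-dimethyl-3a,6a-dihydro-4H-cyclopenta[d][1,3]dioxol-4-one
Product: 11 (4S,5R)-5-[(1S)-1-{[tert-butyl(dimethyl)silyl]oxy}pentadecyl]-4,5-dihydroxycyclopent-2-en-1-one
Conditions: TFA–H2O (9:1), CH2Cl2, 0 °C, stopped at full conversion
Reagents that add atoms: none
Why: Acid hydrolysis of the isopropylidene acetal breaks only the bonds at the acetal carbon, so C4 and C5 keep their configuration, and the secondary silyl ether beside a quaternary carbon should hydrolyse much more slowly under these conditions.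

**Step 7**
Reactants: 11 (4S,5R)-5-[(1S)-1-{[tert-butyl(dimethyl)silyl]oxy}pentadecyl]-4,5-dihydroxycyclopent-2-en-1-one
Product: 12 (1S,5R)-5-[(1S)-1-{[tert-butyl(dimethyl)silyl]oxy}pentadecyl]-5-hydroxy-4-oxocyclopent-2-en-1-yl acetate
Conditions: Ac2O, pyridine, DMAP (cat.), CH2Cl2, 0 °C
Reagents that add atoms: acetic anhydride, CC(=O)OC(C)=O
Why: In this DMAP-catalysed acylation the secondary allylic C4–OH should react far faster than the tertiary α-ketol C5–OH, O1' is blocked, and the acetate cannot be lost by E1cB elimination because C5 carries no hydrogen.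

**Step 8**
Reactants: 12 (1S,5R)-5-[(1S)-1-{[tert-butyl(dimethyl)silyl]oxy}pentadecyl]-5-hydroxy-4-oxocyclopent-2-en-1-yl acetate
Product: 13 (1S,5S)-5-hydroxy-5-[(1S)-1-hydroxypentadecyl]-4-oxocyclopent-2-en-1-yl acetate (target)
Conditions: HF·pyridine, pyridine, THF, 0 °C → rt (plastic vessel)
Reagents that add atoms: none
Why: Fluoride-mediated desilylation in a buffered, weakly acidic medium should spare the acetate and the enone and avoid the acetyl migration and retro-aldol that a basic fluoride source could trigger; no stereocentre is touched.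

**Compound list**
1 | (1S,4R)-cis-4-acetoxycyclopent-2-en-1-ol [= (1R,4S)-4-hydroxycyclopent-2-en-1-yl acetate] | CC(=O)O[C@@H]1C[C@H](O)C=C1 | starting material
2 | (1R,2R,3R,4S)-2,3,4-trihydroxycyclopentyl acetate | CC(=O)O[C@@H]1C[C@H](O)[C@@H](O)[C@H]1O | intermediate
3 | (3aS,4R,6S,6aR)-6-hydroxy-2,2-dimethyltetrahydro-4H-cyclopenta[d][1,3]dioxol-4-yl acetate | CC(=O)O[C@@H]1C[C@H](O)[C@H]2OC(C)(C)O[C@@H]12 | intermediate
4 | (3aS,4R,6aS)-2,2-dimethyl-6-oxotetrahydro-4H-cyclopenta[d][1,3]dioxol-4-yl acetate (keto acetate, not isolated) | CC(=O)O[C@@H]1CC(=O)[C@H]2OC(C)(C)O[C@@H]12 | intermediate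
5 | (3aS,6aS)-2,2-dimethyl-3a,6a-dihydro-4H-cyclopenta[d][1,3]dioxol-4-one | O=C1C=C[C@@H]2OC(C)(C)O[C@H]12 | intermediate
6 | pentadecanal | CCCCCCCCCCCCCCC=O | starting material
7 | lithium (6aS)-2,2-dimethyl-6aH-cyclopenta[d][1,3]dioxol-4-olate (lithium enolate, not isolated) | [Li+].[O-]C1=C2OC(C)(C)O[C@H]2C=C1 | intermediate
8 | lithium (1S)-1-[(3aS,6aS)-2,2-dimethyl-4-oxo-3a,6a-dihydro-4H-cyclopenta[d][1,3]dioxol-3a-yl]pentadecan-1-olate (lithium aldolate, not isolated) | [Li+].CCCCCCCCCCCCCC[C@H]([O-])[C@@]1(OC(C)(C)O2)C(=O)C=C[C@@H]12 | intermediate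
9 | (3aS,6aS)-3a-[(1S)-1-hydroxypentadecyl]-2,2-dimethyl-3a,6a-dihydro-4H-cyclopenta[d][1,3]dioxol-4-one | CCCCCCCCCCCCCC[C@H](O)[C@@]1(OC(C)(C)O2)C(=O)C=C[C@@H]12 | intermediate
10 | (3aR,6aS)-3a-[(1S)-1-{[tert-butyl(dimethyl)silyl]oxy}pentadecyl]-2,2-dimethyl-3a,6a-dihydro-4H-cyclopenta[d][1,3]dioxol-4-one | CCCCCCCCCCCCCC[C@H](O[Si](C)(C)C(C)(C)C)[C@@]1(OC(C)(C)O2)C(=O)C=C[C@@H]12 | intermediate
11 | (4S,5R)-5-[(1S)-1-{[tert-butyl(dimethyl)silyl]oxy}pentadecyl]-4,5-dihydroxycyclopent-2-en-1-one | CCCCCCCCCCCCCC[C@H](O[Si](C)(C)C(C)(C)C)[C@@]1(O)C(=O)C=C[C@@H]1O | intermediate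
12 | (1S,5R)-5-[(1S)-1-{[tert-butyl(dimethyl)silyl]oxy}pentadecyl]-5-hydroxy-4-oxocyclopent-2-en-1-yl acetate | CCCCCCCCCCCCCC[C@H](O[Si](C)(C)C(C)(C)C)[C@@]1(O)C(=O)C=C[C@@H]1OC(C)=O | intermediate
13 | (1S,5S)-5-hydroxy-5-[(1S)-1-hydroxypentadecyl]-4-oxocyclopent-2-en-1-yl acetate | CCCCCCCCCCCCCC[C@H](O)[C@@]1(O)C(=O)C=C[C@@H]1OC(C)=O | target

**Step count**
Total step count: 8. Longest linear sequence: 8 steps (1 → 13); pentadecanal 6 enters directly in step 4.

**Steps most likely to fail**

Step 4 (key aldol addition).
- **Risk:** The cross-conjugated lithium enolate may break down by β-elimination of O4 or by self-Michael addition. The hindered aldolate may revert. Leakage through non-chair transition states would erode control at C1'.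
- **Fallback:** The basic enolate is replaced by a Mukaiyama aldol addition, setting out from 5. TBSOTf, Et3N, CH2Cl2, 0 °C should give the silyl dienol ether tert-butyl{[(6aS)-2,2-dimethyl-6aH-cyclopenta[d][1,3]dioxol-4-yl]oxy}dimethylsilane F1. F1 is used at once, because as a cyclopentadiene it is prone to hydrogen shift and dimerisation. Addition to 6 promoted by BF3·OEt2 in CH2Cl2 at −78 °C is not reversible under these conditions and comes back to the route at 9.
- **Stereocontrol in the fallback:** C5 is still fixed by the convex face of the bicycle. C1' would be set by an open transition state, so a separation of C1' epimers may be needed.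

Step 6 (acetonide hydrolysis beside the silyl ether).
- **Risk:** The O1' silyl group may be lost at a rate comparable with the slow hydrolysis of the electron-poor dioxolane. That would erase the differentiation of O1' from O4.
- **Fallback:** Chemical differentiation is given up in favour of an enzyme, setting out from 9. Aqueous TFA removes the acetonide to give the triol (4S,5S)-4,5-dihydroxy-5-[(1S)-1-hydroxypentadecyl]cyclopent-2-en-1-one F2. A lipase-catalysed transesterification (immobilised Candida antarctica lipase B, vinyl acetate, MTBE, rt) should then acetylate only the exposed ring carbinol O4. The tertiary O5–H is not accepted by lipases, and O1'–H lies between a quaternary carbon and the C14 chain. This comes back to the route at 13.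

Step 8 (final desilylation).
- **Risk:** The hindered silyl ether may cleave slowly. Long exposure could then cause acetyl migration from O4 towards O5 and O1', or decay of the sensitive enone.
- **Fallback:** The fluoride-labile group is replaced by an oxidatively cleaved one, setting out from 9. The sequence is:
  - 4-methoxybenzyl 2,2,2-trichloroacetimidate, La(OTf)3 (cat.), toluene, rt should give (3aS,6aS)-3a-{(1S)-1-[(4-methoxybenzyl)oxy]pentadecyl}-2,2-dimethyl-3a,6a-dihydro-4H-cyclopenta[d][1,3]dioxol-4-one F3.
  - 1 M aqueous HCl–THF, which benzyl-type ethers tolerate, opens the acetonide to (4S,5R)-4,5-dihydroxy-5-{(1S)-1-[(4-methoxybenzyl)oxy]pentadecyl}cyclopent-2-en-1-one F4.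
  - Ac2O, pyridine, DMAP gives (1S,5S)-5-hydroxy-5-{(1S)-1-[(4-methoxybenzyl)oxy]pentadecyl}-4-oxocyclopent-2-en-1-yl acetate F5.
  - DDQ in CH2Cl2–pH 7 buffer at 0 °C removes the benzyl-type ether under neutral conditions and comes back to the route at 13.

**Further compounds**
F1 | step 4 | tert-butyl{[(6aS)-2,2-dimethyl-6aH-cyclopenta[d][1,3]dioxol-4-yl]oxy}dimethylsilane | CC(C)(C)[Si](C)(C)OC1=C2OC(C)(C)O[C@H]2C=C1
F2 | step 6 | (4S,5S)-4,5-dihydroxy-5-[(1S)-1-hydroxypentadecyl]cyclopent-2-en-1-one | CCCCCCCCCCCCCC[C@H](O)[C@@]1(O)C(=O)C=C[C@@H]1O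
F3 | step 8 | (3aS,6aS)-3a-{(1S)-1-[(4-methoxybenzyl)oxy]pentadecyl}-2,2-dimethyl-3a,6a-dihydro-4H-cyclopenta[d][1,3]dioxol-4-one | CCCCCCCCCCCCCC[C@H](OCc1ccc(OC)cc1)[C@@]1(OC(C)(C)O2)C(=O)C=C[C@@H]12
F4 | step 8 | (4S,5R)-4,5-dihydroxy-5-{(1S)-1-[(4-methoxybenzyl)oxy]pentadecyl}cyclopent-2-en-1-one | CCCCCCCCCCCCCC[C@H](OCc1ccc(OC)cc1)[C@@]1(O)C(=O)C=C[C@@H]1O
F5 | step 8 | (1S,5S)-5-hydroxy-5-{(1S)-1-[(4-methoxybenzyl)oxy]pentadecyl}-4-oxocyclopent-2-en-1-yl acetate | CCCCCCCCCCCCCC[C@H](OCc1ccc(OC)cc1)[C@@]1(O)C(=O)C=C[C@@H]1OC(C)=O
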